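At late times the teal run, which is this very flask followed so far, barely moves: open intermediate reads 33.5 % at 4.00 d and 33.6 % at 8.00 d, lower than the 58.9 % at 0.333 d. I charge the same recipe again, and my one decision is when to stop it.

| flask | substrate | coupling partner | free catalyst | remark | time |
|---|---|---|---|---|---|
| teal | 1.5 M | 1 equiv | 0.05 mol% | the very flask that is asked about, followed so far |  |
| flask | 1.5 M | 1.00 equiv | 0.05 mol% |  | 15 d |

teal run (percent of the substrate charged)

| time / d | open intermediate / % | target / % |
|---|---|---|
| 0.0833 | 42.3 | 2.0 |
| 0.167 | 55.8 | 5.5 |
| 0.333 | 58.9 | 12.7 |
| 0.833 | 48.2 | 28.2 |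
| 1.67 | 35.8 | 37.4 |
| 4.00 | 33.5 | 37.8 |
| 8.00 | 33.6 | 37.2 |

(each reading ± 0.5 percentage points)



* when, up to 15 d, the flask holds most open intermediate
* the amount of open intermediate, in percent of the substrate charged, at that time
* the first time at which open intermediate reaches 42 %, in the same percent

Let y and p be open intermediate and target as fractions of the substrate charged. Between two readings I compare the gain of y + p with the gain of p, and I claim no more for their ratio than that M minus one equals Δy/Δp:

M = Δ(y + p) / Δp

around 0.250 d: M = 1.43

around 0.583 d: M = 0.310

I carry this gain ratio. While it stands above one and p is rising, y rises, and between these two moments it falls. Both values are readings with the scatter of their points. Taking ln M as straight in time between those two moments, M reaches one at 0.328 d, and there I would stop.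

The forecast says 0.3 d, 59.3 % and 0.082 d, on the grounds that “The two rates balance at about 0.29–0.30 d”. Its time is earlier than mine.

The flask peaks at 0.298 d with 59.7 %, and reaches the level at 0.0870 d, so the forecast holds. At 0.372 d, later than my stop, it still holds 59.1 %. The peak lies between the moments where M read 1.43 and 0.310, so my stop stands for the next run.

    substrate + free catalyst ⇌ free catalyst + open intermediate (K = 3.40, k = 0.125 /M/s)
    free catalyst + open intermediate ⇌ catalyst intermediate (K = 2.37 /M, k = 0.0199 /M/s)
    coupling partner + catalyst intermediate → free catalyst + target (k = 0.118 /M/s)
    target + free catalyst ⇌ isomer of the product + free catalyst, rate k4*[free catalyst]*[target] forward; the back reaction follows from the equilibrium constant (K = 0.560, k = 0.0234 /M/s)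
    coupling partner → decomposed reagent (k = 7.33 × 10⁻⁶ /s)
    free catalyst ⇌ dormant form (K = 0.840, k = 8.09 × 10⁻⁶ /s)

The steps that change y and p in these equations each carry a form of the catalyst, so at 0.085 mol% of free catalyst I expect M at equal fractions to stay near what it was, and the crossing to come at about the same height. That neighbour flask gives 59.7 %.

The runs are simulated for an exercise; noise was put on by code.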